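**Retrosynthetic overview**
1. The C3–C6 tetramethylene tether is the four ring carbons of a 2,5-disubstituted thiophene; the last step (Raney Ni) destroys the heteroaromatic ring and removes the two O-benzyl groups in the same flask.
2. C7–C8 ketol: thiophene-2-carbaldehyde 8 plus 1-nitrohexane (asymmetric Henry reaction, then Nef reaction through a silyl nitronate).
3. Aldehyde and C2 acetate: thienyl carbinol 4 by α-lithiation, formylation and in-flask acetylation; 4 from ketone 3 by asymmetric transfer hydrogenation.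
4. Ketone 3: 2-acetylthiophene plus 1,3-bis(benzyloxy)-5-bromobenzene by Pd-catalysed α-arylation.
5. Rings: none is formed; the benzene and thiophene rings are bought, and the thiophene ring is destroyed in the last step.

Assumption: 1, 2 and 9 are bought; where a chiral ligand or catalyst is used, its sense is given as the carbonyl face it must attack, to be confirmed by Mosher ester analysis on the first batch.

**Route**

Step 1
Reactants: 1 2-acetylthiophene; 2 1,3-bis(benzyloxy)-5-bromobenzene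
Product: 3 2-[3,5-bis(benzyloxy)phenyl]-1-(thiophen-2-yl)ethan-1-one
Conditions: Pd(OAc)2 (2 mol%), Xantphos (2.4 mol%), NaOtBu (2.2 equiv), 1 (1.5 equiv), toluene, 80 °C
Reagents that add atoms: none
Why: Buchwald–Hartwig-type Pd-catalysed α-arylation of the methyl ketone enolate gives the benzyl thienyl ketone in one operation; the excess of 1 and the wide-bite-angle ligand hold back diarylation, and no stereocentre is formed.

Step 2
Reactants: 3 2-[3,5-bis(benzyloxy)phenyl]-1-(thiophen-2-yl)ethan-1-one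
Product: 4 (1S)-2-[3,5-bis(benzyloxy)phenyl]-1-(thiophen-2-yl)ethan-1-ol
Conditions: RuCl(p-cymene)[(S,S)-TsDPEN] (1 mol%), HCO2H–Et3N (5:2), EtOAc, 30 °C
Reagents that add atoms: none
Why: Noyori asymmetric transfer hydrogenation delivers hydride to the Re face of the heteroaryl ketone (the sense that gives (S)-1-phenylethanol from acetophenone), which sets the future C2 carbinol as (S); this becomes (R) by priority change alone once the thienyl carbon is a CH2.

Step 3
Reactants: 4 (1S)-2-[3,5-bis(benzyloxy)phenyl]-1-(thiophen-2-yl)ethan-1-ol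
Product: 8 (1S)-2-[3,5-bis(benzyloxy)phenyl]-1-(5-formylthiophen-2-yl)ethyl acetate, via dilithio alkoxide 5 (not isolated), via dilithium DMF adduct 6 (not isolated), via hydroxy aldehyde 7 (not isolated)
Conditions: n-BuLi (2.2 equiv), THF, −78 → −20 °C; DMF, −78 → 0 °C; AcOH; then Ac2O, Et3N, DMAP (cat.), 0 °C → rt
Reagents that add atoms: N,N-dimethylformamide CN(C)C=O; acetic anhydride CC(=O)OC(C)=O
Why: The first equivalent of n-BuLi makes the alkoxide and the second removes the thiophene C5–H, the most acidic C–H left (α-lithiation of thiophene); Bouveault formylation with DMF and DMAP-catalysed O-acetylation of the released alcohol then install the aldehyde and the C2 acetate without touching the stereocentre.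

Step 4
Reactants: 8 (1S)-2-[3,5-bis(benzyloxy)phenyl]-1-(5-formylthiophen-2-yl)ethyl acetate; 9 1-nitrohexane
Product: 10 (1S)-2-[3,5-bis(benzyloxy)phenyl]-1-{5-[(1S)-1-hydroxy-2-nitroheptyl]thiophen-2-yl}ethyl acetate (both epimers at the nitro carbon)
Conditions: Cu(OAc)2·H2O (10 mol%), indane-fused bis(oxazoline) ligand (Si-face-directing enantiomer, 11 mol%), 9 (8 equiv), EtOH, 0 °C → rt
Reagents that add atoms: none
Why: Copper–bis(oxazoline)-catalysed asymmetric Henry (nitroaldol) reaction with nitronate attack on the Si face of the aldehyde (the sense that gives (R)-2-nitro-1-phenylethanol from benzaldehyde and nitromethane) sets the future C7 carbinol as (S) under catalyst control; the acetate tolerates the weakly basic medium, and the nitro-bearing carbon needs no control because it becomes the ketone.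

Step 5
Reactants: 10 (1S)-2-[3,5-bis(benzyloxy)phenyl]-1-{5-[(1S)-1-hydroxy-2-nitroheptyl]thiophen-2-yl}ethyl acetate
Product: 14 (1S)-2-[3,5-bis(benzyloxy)phenyl]-1-{5-[(1S)-1-hydroxy-2-oxoheptyl]thiophen-2-yl}ethyl acetate, via O-trimethylsilyl nitro ether 11 (not isolated), via trimethylsilyl nitronate 12 (not isolated), via trimethylsilyloxy ketone 13 (not isolated)
Conditions: Me3SiCl, imidazole, CH2Cl2, 0 °C; DBU, Me3SiCl, 0 °C → rt; mCPBA, 0 °C; aq. citric acid, THF
Reagents that add atoms: 3-chloroperbenzoic acid OOC(=O)c1cccc(Cl)c1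
Why: Oxidative Nef reaction through a silyl nitronate: O-silylation first shuts off the retro-Henry path that would scramble C7, the silyl nitronate is then cleaved by the peracid to the ketone far faster than the peracid attacks the thiophene, and the acidic work-up removes the labile Me3Si ether, so C7 is never exposed to base as a free nitro alcohol.

Step 6
Reactants: 14 (1S)-2-[3,5-bis(benzyloxy)phenyl]-1-{5-[(1S)-1-hydroxy-2-oxoheptyl]thiophen-2-yl}ethyl acetate
Product: 16 (2R,7R)-1-(3,5-dihydroxyphenyl)-7-hydroxy-8-oxotridecan-2-yl acetate, via desulfurised bis(benzyl ether) 15 (not isolated)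
Conditions: Raney Ni (W-2, washed neutral, large excess), H2 (1 atm), EtOH–EtOAc, 25 → 40 °C
Reagents that add atoms: none
Why: Reductive desulfurisation of the thiophene with Raney Ni (thiophene as a latent tetramethylene chain) destroys the heteroaromatic ring and turns its four carbons into C3–C6, and the same catalyst hydrogenolyses the two aryl benzyl ethers; both carbinol centres keep their geometry and become (2R,7R) by priority change only, while the neutral catalyst and low temperature are chosen to spare the ketone and the acetate.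

**Compound list**
1 | 2-acetylthiophene | CC(=O)c1cccs1 | starting material
2 | 1,3-bis(benzyloxy)-5-bromobenzene | Brc1cc(OCc2ccccc2)cc(OCc2ccccc2)c1 | starting material
3 | 2-[3,5-bis(benzyloxy)phenyl]-1-(thiophen-2-yl)ethan-1-one | O=C(Cc1cc(OCc2ccccc2)cc(OCc2ccccc2)c1)c1cccs1 | intermediate
4 | (1S)-2-[3,5-bis(benzyloxy)phenyl]-1-(thiophen-2-yl)ethan-1-ol | O[C@@H](Cc1cc(OCc2ccccc2)cc(OCc2ccccc2)c1)c1cccs1 | intermediate
5 | lithium (1S)-2-[3,5-bis(benzyloxy)phenyl]-1-(5-lithiothiophen-2-yl)ethan-1-olate (in flask) | [Li]O[C@@H](Cc1cc(OCc2ccccc2)cc(OCc2ccccc2)c1)c1ccc([Li])s1 | intermediate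
6 | dilithium alkoxide of the DMF adduct of 5 (in flask) | [Li]O[C@@H](Cc1cc(OCc2ccccc2)cc(OCc2ccccc2)c1)c1ccc(C(O[Li])N(C)C)s1 | intermediate
7 | 5-{(1S)-2-[3,5-bis(benzyloxy)phenyl]-1-hydroxyethyl}thiophene-2-carbaldehyde (in flask) | O[C@@H](Cc1cc(OCc2ccccc2)cc(OCc2ccccc2)c1)c1ccc(C=O)s1 | intermediate
8 | (1S)-2-[3,5-bis(benzyloxy)phenyl]-1-(5-formylthiophen-2-yl)ethyl acetate | CC(=O)O[C@@H](Cc1cc(OCc2ccccc2)cc(OCc2ccccc2)c1)c1ccc(C=O)s1 | intermediate
9 | 1-nitrohexane | CCCCCC[N+](=O)[O-] | starting material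
10 | (1S)-2-[3,5-bis(benzyloxy)phenyl]-1-{5-[(1S)-1-hydroxy-2-nitroheptyl]thiophen-2-yl}ethyl acetate (epimers at the nitro carbon) | CCCCCC([N+](=O)[O-])[C@H](O)c1ccc(s1)[C@H](Cc1cc(OCc2ccccc2)cc(OCc2ccccc2)c1)OC(C)=O | intermediate
11 | (1S)-2-[3,5-bis(benzyloxy)phenyl]-1-{5-[(1S)-2-nitro-1-(trimethylsilyloxy)heptyl]thiophen-2-yl}ethyl acetate (in flask) | CCCCCC([N+](=O)[O-])[C@H](O[Si](C)(C)C)c1ccc(s1)[C@H](Cc1cc(OCc2ccccc2)cc(OCc2ccccc2)c1)OC(C)=O | intermediate
12 | trimethylsilyl nitronate of 11 (in flask) | CCCCCC(=[N+]([O-])O[Si](C)(C)C)[C@H](O[Si](C)(C)C)c1ccc(s1)[C@H](Cc1cc(OCc2ccccc2)cc(OCc2ccccc2)c1)OC(C)=O | intermediate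
13 | (1S)-2-[3,5-bis(benzyloxy)phenyl]-1-{5-[(1S)-2-oxo-1-(trimethylsilyloxy)heptyl]thiophen-2-yl}ethyl acetate (in flask) | CCCCCC(=O)[C@H](O[Si](C)(C)C)c1ccc(s1)[C@H](Cc1cc(OCc2ccccc2)cc(OCc2ccccc2)c1)OC(C)=O | intermediate
14 | (1S)-2-[3,5-bis(benzyloxy)phenyl]-1-{5-[(1S)-1-hydroxy-2-oxoheptyl]thiophen-2-yl}ethyl acetate | CCCCCC(=O)[C@H](O)c1ccc(s1)[C@H](Cc1cc(OCc2ccccc2)cc(OCc2ccccc2)c1)OC(C)=O | intermediate
15 | (2R,7R)-1-[3,5-bis(benzyloxy)phenyl]-7-hydroxy-8-oxotridecan-2-yl acetate (in flask) | CCCCCC(=O)[C@H](O)CCCC[C@H](Cc1cc(OCc2ccccc2)cc(OCc2ccccc2)c1)OC(C)=O | intermediate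
16 | (2R,7R)-1-(3,5-dihydroxyphenyl)-7-hydroxy-8-oxotridecan-2-yl acetate (CNP0374719.1) | CCCCCC(=O)[C@H](O)CCCC[C@H](Cc1cc(O)cc(O)c1)OC(C)=O | target

**Summary**
Total step count: 6. Longest linear sequence: 6 (1 or 2 → 16).

**Steps most likely to fail**

Step 6 is the most exposed. The free thenylic ketol of 14 may be reduced at C8, hydrogenolysed or epimerised at C7 before the sulfur is gone, and the thenylic acetate may be hydrogenolysed. The fallback sets out from 14 and comes back at 16. Silylate the C7 hydroxyl (TBSOTf, 2,6-lutidine, CH2Cl2, −78 °C) to the tert-butyldimethylsilyl ether F1, which can no longer tautomerise. Desulfurise only (Raney Ni, EtOH, 50 °C, no H2 atmosphere) to the saturated silyloxy ketone F2. Return any over-reduced C8 carbinol F3 to F2 with Dess–Martin periodinane, which is unambiguous here because C8–OH is the only free hydroxyl. Cleave the benzyl ethers separately with H2 over Pd(OH)2/C in EtOAc to the resorcinol silyl ether F4, and desilylate with HF·pyridine in THF to reach 16.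

Step 5 can fail through incomplete silyl nitronate formation at the hindered secondary nitro carbon or through peracid attack on the electron-rich thiophene. The fallback drops the nitro chemistry, sets out from aldehyde 8 and comes back at 14. A catalytic asymmetric Nozaki–Hiyama–Kishi coupling with 2-bromohept-1-ene (CrCl2 cat., NiCl2(2,9-dimethyl-1,10-phenanthroline) cat., chiral sulfonamide–oxazoline ligand, Mn, Cp2ZrCl2, LiCl, MeCN; Si-face addition) gives the allylic alcohol F5. Protection (Et3SiCl, imidazole, DMF) gives the triethylsilyl ether F6. Lemieux–Johnson cleavage of the 1,1-disubstituted alkene (OsO4 cat., NaIO4, 2,6-lutidine, dioxane–H2O) gives the silyloxy ketone F7, and HF·pyridine in THF releases 14.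

Step 4 can give low conversion or eroded ee, because the 5-alkylthiophene aldehyde is electron-rich and the Henry reaction is reversible. The fallback sets out from 1-nitrohexane 9 (with 8) and comes back at 11. Convert 9 into trimethylsilyl hexane-1-nitronate F8 (Me3SiCl, Et3N, MeCN). Add F8 to aldehyde 8 at −78 °C in THF under a chiral C2-symmetric N-spiro quaternary ammonium bifluoride (fluoride-triggered silyl nitroaldol, Si-face selective). The silyl group is transferred to oxygen in the C–C bond-forming event, so the O-silyl nitro ether 11 is obtained directly and enters step 5 at its second stage.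

**Further compounds**
F1 | step 6 | (1S)-2-[3,5-bis(benzyloxy)phenyl]-1-{5-[(1S)-1-(tert-butyldimethylsilyloxy)-2-oxoheptyl]thiophen-2-yl}ethyl acetate | CCCCCC(=O)[C@H](O[Si](C)(C)C(C)(C)C)c1ccc(s1)[C@H](Cc1cc(OCc2ccccc2)cc(OCc2ccccc2)c1)OC(C)=O
F2 | step 6 | (2R,7R)-1-[3,5-bis(benzyloxy)phenyl]-7-(tert-butyldimethylsilyloxy)-8-oxotridecan-2-yl acetate | CCCCCC(=O)[C@H](O[Si](C)(C)C(C)(C)C)CCCC[C@H](Cc1cc(OCc2ccccc2)cc(OCc2ccccc2)c1)OC(C)=O
F3 | step 6 | (2R,7R)-1-[3,5-bis(benzyloxy)phenyl]-7-(tert-butyldimethylsilyloxy)-8-hydroxytridecan-2-yl acetate (C8 epimers) | CCCCCC(O)[C@H](O[Si](C)(C)C(C)(C)C)CCCC[C@H](Cc1cc(OCc2ccccc2)cc(OCc2ccccc2)c1)OC(C)=O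
F4 | step 6 | (2R,7R)-7-(tert-butyldimethylsilyloxy)-1-(3,5-dihydroxyphenyl)-8-oxotridecan-2-yl acetate | CCCCCC(=O)[C@H](O[Si](C)(C)C(C)(C)C)CCCC[C@H](Cc1cc(O)cc(O)c1)OC(C)=O
F5 | step 5 | (1S)-2-[3,5-bis(benzyloxy)phenyl]-1-{5-[(1S)-1-hydroxy-2-methylideneheptyl]thiophen-2-yl}ethyl acetate | C=C(CCCCC)[C@H](O)c1ccc(s1)[C@H](Cc1cc(OCc2ccccc2)cc(OCc2ccccc2)c1)OC(C)=O
F6 | step 5 | (1S)-2-[3,5-bis(benzyloxy)phenyl]-1-{5-[(1S)-2-methylidene-1-(triethylsilyloxy)heptyl]thiophen-2-yl}ethyl acetate | C=C(CCCCC)[C@H](O[Si](CC)(CC)CC)c1ccc(s1)[C@H](Cc1cc(OCc2ccccc2)cc(OCc2ccccc2)c1)OC(C)=O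
F7 | step 5 | (1S)-2-[3,5-bis(benzyloxy)phenyl]-1-{5-[(1S)-2-oxo-1-(triethylsilyloxy)heptyl]thiophen-2-yl}ethyl acetate | CCCCCC(=O)[C@H](O[Si](CC)(CC)CC)c1ccc(s1)[C@H](Cc1cc(OCc2ccccc2)cc(OCc2ccccc2)c1)OC(C)=O
F8 | step 4 | trimethylsilyl hexane-1-nitronate | CCCCCC=[N+]([O-])O[Si](C)(C)C
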